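## Retrosynthetic overview

1. The acetate and γ-lactone come from a diol tert-butyl ester. That ester comes from hydride opening of a cis-3,4-disubstituted 5-menthyloxybutyrolactone: the acetal carbon becomes CH2OAc and the old lactone C=O becomes the lactone OCH2.
2. The bond from the quaternary carbon to the side chain comes from a tertiary hydroazulenyl radical (made from the tertiary alcohol) and an enantiopure 3-substituted 5-(d-menthyloxy)butenolide.
3. The exocyclic methylene comes from Peterson methylenation of a bicyclic β-hydroxy ketone.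
4. Key disconnection: both carbocycles form at once from the acyclic, achiral 11-methyldodeca-5,10-diene-2,7-dione by a hydrogen-atom-transfer Giese cyclization followed by an aldol addition.
5. Ring order: the seven-membered ring forms first, the five-membered ring second (same operation), and the γ-lactone last.

Assumption: the key step starts from an achiral compound, so 9–12 are racemic and are drawn as the enantiomer that goes on to the target. The two diastereomers formed in step 10 from racemic 12 and enantiopure 21 are taken to be separable by chromatography, which caps that step at 50 %.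

## Route

Step 1
Reactants: 1 dimethyl (2-oxopropyl)phosphonate; 2 1-bromo-3-methylbut-2-ene
Product: 3 dimethyl (6-methyl-2-oxohept-5-en-1-yl)phosphonate
Conditions: NaH, THF, 0 °C; n-BuLi, 0 °C; then 2, 0 °C to rt; aqueous work-up
Reagents that add atoms: none
Why: In this dianion alkylation of a β-ketophosphonate, the more basic terminal carbanion displaces bromide from 2 by SN2, and no stereocenter is formed.

Step 2
Reactants: 4 hex-5-en-2-one
Product: 6 4-oxopentanal, via secondary ozonide 5 (not isolated)
Conditions: O3, CH2Cl2, −78 °C; then Me2S, −78 °C to rt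
Reagents that add atoms: ozone, [O-][O+]=O
Why: Criegee ozonolysis with reductive work-up cleaves the only alkene and leaves the ketone untouched.

Step 3
Reactants: 3 dimethyl (6-methyl-2-oxohept-5-en-1-yl)phosphonate; 6 4-oxopentanal
Product: 7 (5E)-11-methyldodeca-5,10-diene-2,7-dione
Conditions: LiCl, i-Pr2NEt, MeCN, rt
Reagents that add atoms: none
Why: The Masamune–Roush variant of the Horner–Wadsworth–Emmons olefination is mild enough to spare the 1,4-dicarbonyl unit, reacts only at the aldehyde and gives the E-enone.

Step 4 (key step)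
Reactants: 7 (5E)-11-methyldodeca-5,10-diene-2,7-dione
Product: 10 rac-(3S,3aR,8aR)-3-hydroxy-3,8,8-trimethyloctahydroazulen-4(1H)-one, via tertiary alkyl radical 8 (not isolated), via monocyclic iron enolate 9 (not isolated)
Conditions: Fe(acac)3 (30 mol %), PhSiH3 (2.5 equiv), EtOH (5 equiv), 1,2-dichloroethane, 0.01 M, 60 °C
Reagents that add atoms: none
Why: Metal-hydride hydrogen-atom transfer to the electron-rich trisubstituted alkene gives radical 8, its 7-endo-trig Giese addition to the enone β-carbon closes the seven-membered ring and makes the gem-dimethyl carbon, and reduction of the α-keto radical to the regiodefined enolate 9 triggers an intramolecular aldol addition to the methyl ketone (radical–polar crossover bicyclization), in which the two-carbon tether allows only the cis ring fusion and the chelate-controlled carbinol configuration is erased later.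

Step 5
Reactants: 10 rac-(3S,3aR,8aR)-3-hydroxy-3,8,8-trimethyloctahydroazulen-4(1H)-one
Product: 12 rac-(3S,3aS,8aR)-3,8,8-trimethyl-4-methylidenedecahydroazulen-3-ol, via hydroxysilane diol 11 (not isolated)
Conditions: Me3SiCH2Li (3 equiv), CeCl3 (3 equiv), THF, −78 to 0 °C; then 1 M HCl, rt
Reagents that add atoms: (trimethylsilyl)methyllithium, [Li]C[Si](C)(C)C
Why: The cerium-modified Peterson olefination uses a weakly basic organocerium reagent that adds to the enolizable β-hydroxy ketone without retro-aldol cleavage or epimerization of the ring-fusion CH, and acid-induced loss of silanol gives the exocyclic methylene.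

Step 6
Reactants: 13 furfural
Product: 14 5-hydroxyfuran-2(5H)-one
Conditions: O2, rose bengal (cat.), hν, MeOH, rt
Reagents that add atoms: dioxygen, O=O
Why: Singlet-oxygen [4+2] photooxygenation of the furan gives an endoperoxide that methanol deformylates to the racemic, configurationally labile γ-hydroxybutenolide.

Step 7
Reactants: 14 5-hydroxyfuran-2(5H)-one; 15 (1S,2R,5S)-(+)-menthol
Product: 16 (5S)-5-[(1S,2R,5S)-menthyloxy]furan-2(5H)-one
Conditions: neat, 100 °C; crystallization from petroleum ether; mother liquor re-equilibrated with p-TsOH (cat.) and recrystallized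
Reagents that add atoms: none
Why: Thermal acetalization gives both acetal epimers, and crystallization-induced epimerization funnels them into the crystalline (5S)-d-menthyl acetal, which is the source of absolute configuration for the whole route.

Step 8
Reactants: 16 (5S)-5-[(1S,2R,5S)-menthyloxy]furan-2(5H)-one
Product: 18 (5S)-3-bromo-5-[(1S,2R,5S)-menthyloxy]furan-2(5H)-one, via dibromolactone 17 (not isolated)
Conditions: Br2, CH2Cl2, 0 °C; then pyridine, 0 °C to rt
Reagents that add atoms: bromine, BrBr
Why: In this bromination–dehydrobromination, the acidic α-H is lost together with the β-bromide, so the bromine stays at the α-carbon and the weak base leaves the acetal center untouched.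

Step 9
Reactants: 18 (5S)-3-bromo-5-[(1S,2R,5S)-menthyloxy]furan-2(5H)-one; 19 tert-butyl bromoacetate
Product: 21 tert-butyl [(5S)-5-[(1S,2R,5S)-menthyloxy]-2-oxo-2,5-dihydrofuran-3-yl]acetate, via Reformatsky reagent 20 (not isolated)
Conditions: Zn dust, 19, THF, rt; then 18, Pd(dba)2 (3 mol %), P(t-Bu)3 (3 mol %), rt
Reagents that add atoms: none
Why: In this Negishi-type cross-coupling of a zinc ester enolate with an electron-poor alkenyl bromide, oxidative addition is fast and the neutral zinc enolate neither adds in a conjugate sense nor epimerizes the acetal.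

Step 10
Reactants: 12 rac-(3S,3aS,8aR)-3,8,8-trimethyl-4-methylidenedecahydroazulen-3-ol; 21 tert-butyl [(5S)-5-[(1S,2R,5S)-menthyloxy]-2-oxo-2,5-dihydrofuran-3-yl]acetate
Product: 23 tert-butyl {(3R,4R,5S)-5-[(1S,2R,5S)-menthyloxy]-2-oxo-4-[(3R,3aS,8aR)-3,8,8-trimethyl-4-methylidenedecahydroazulen-3-yl]oxolan-3-yl}acetate, via benzoxazoline adduct 22 (not isolated)
Conditions: 5,7-di-tert-butyl-3-phenylbenzoxazolium tetrafluoroborate, pyridine, MTBE, rt; then 21, [Ir(ppy)2(dtbbpy)]PF6 (2 mol %), NaOAc, MTBE–DMA, 450 nm LEDs, rt; chromatography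
Reagents that add atoms: none
Why: In this deoxygenative Giese reaction, photoredox oxidation, deprotonation and β-scission of 22 release the tertiary radical, which bonds through the convex face of the cis-hydroazulene (quaternary carbon) and anti to the menthyloxy group (adjacent CH), after which the enolate is protonated anti to the new bulky group (cis-3,4-lactone), so the drawn enantiomer of 12 gives 23 and its antipode gives a diastereomer that is removed.

Step 11
Reactants: 23 tert-butyl {(3R,4R,5S)-5-[(1S,2R,5S)-menthyloxy]-2-oxo-4-[(3R,3aS,8aR)-3,8,8-trimethyl-4-methylidenedecahydroazulen-3-yl]oxolan-3-yl}acetate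
Product: 24 tert-butyl (3R,4R)-5-hydroxy-3-(hydroxymethyl)-4-[(3R,3aS,8aR)-3,8,8-trimethyl-4-methylidenedecahydroazulen-3-yl]pentanoate
Conditions: LiBH4 (3 equiv), THF, 0 °C; aq. NH4Cl
Reagents that add atoms: none
Why: Chemoselective hydride reduction opens the acyloxy acetal, the released hemiacetal expels menthol, and both aldehydes are reduced at once without epimerization, while the tert-butyl ester and the alkene survive.

Step 12
Reactants: 24 tert-butyl (3R,4R)-5-hydroxy-3-(hydroxymethyl)-4-[(3R,3aS,8aR)-3,8,8-trimethyl-4-methylidenedecahydroazulen-3-yl]pentanoate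
Product: 26 (2R)-2-[(3R)-5-oxooxolan-3-yl]-2-[(3R,3aS,8aR)-3,8,8-trimethyl-4-methylidenedecahydroazulen-3-yl]ethyl acetate, via hydroxy lactone 25 (not isolated)
Conditions: CSA (20 mol %), toluene, 60 °C; then Ac2O, pyridine, DMAP (cat.), rt
Reagents that add atoms: acetic anhydride, CC(=O)OC(C)=O
Why: Acid-catalysed lactonization closes the five-membered lactone in preference to the six-membered one, and DMAP-catalysed acetylation caps the remaining primary alcohol without touching any stereocenter.

## Compound list

1 | dimethyl (2-oxopropyl)phosphonate | COP(=O)(CC(C)=O)OC | starting material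
2 | 1-bromo-3-methylbut-2-ene | CC(C)=CCBr | starting material
3 | dimethyl (6-methyl-2-oxohept-5-en-1-yl)phosphonate | COP(=O)(CC(=O)CCC=C(C)C)OC | intermediate
4 | hex-5-en-2-one | CC(=O)CCC=C | starting material
5 | 4-(1,2,4-trioxolan-3-yl)butan-2-one | CC(=O)CCC1OCOO1 | intermediate
6 | 4-oxopentanal | CC(=O)CCC=O | intermediate
7 | (5E)-11-methyldodeca-5,10-diene-2,7-dione | CC(C)=CCCC(=O)/C=C/CCC(C)=O | intermediate
8 | (7E)-2-methyl-6,11-dioxododec-7-en-2-yl radical | C[C](C)CCCC(=O)/C=C/CCC(C)=O | intermediate
9 | rac-4-(3-hydroxy-7,7-dimethylcyclohept-2-en-1-yl)butan-2-one (iron enolate, drawn as the enol) | CC(=O)CC[C@@H]1C=C(O)CCCC1(C)C | intermediate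
10 | rac-(3S,3aR,8aR)-3-hydroxy-3,8,8-trimethyloctahydroazulen-4(1H)-one (cis-fused, OH syn to the ketone) | O=C1CCCC(C)(C)[C@@H]2CC[C@](C)(O)[C@H]12 | intermediate
11 | rac-3,8,8-trimethyl-4-[(trimethylsilyl)methyl]decahydroazulene-3,4-diol (new carbinol center undefined) | C[Si](C)(C)CC1(O)CCCC(C)(C)[C@@H]2CC[C@](C)(O)[C@H]12 | intermediate
12 | rac-(3S,3aS,8aR)-3,8,8-trimethyl-4-methylidenedecahydroazulen-3-ol | C=C1CCCC(C)(C)[C@@H]2CC[C@](C)(O)[C@H]12 | intermediate
13 | furfural | O=Cc1ccco1 | starting material
14 | 5-hydroxyfuran-2(5H)-one (racemic) | O=C1C=CC(O)O1 | intermediate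
15 | (1S,2R,5S)-(+)-menthol | O[C@H]1C[C@@H](C)CC[C@@H]1C(C)C | starting material
16 | (5S)-5-[(1S,2R,5S)-menthyloxy]furan-2(5H)-one | O=C1C=C[C@@H](O[C@H]2C[C@@H](C)CC[C@@H]2C(C)C)O1 | intermediate
17 | (5S)-3,4-dibromo-5-[(1S,2R,5S)-menthyloxy]oxolan-2-one (bromine-bearing centers undefined) | BrC1C(Br)[C@@H](O[C@H]2C[C@@H](C)CC[C@@H]2C(C)C)OC1=O | intermediate
18 | (5S)-3-bromo-5-[(1S,2R,5S)-menthyloxy]furan-2(5H)-one | BrC1=C[C@@H](O[C@H]2C[C@@H](C)CC[C@@H]2C(C)C)OC1=O | intermediate
19 | tert-butyl bromoacetate | CC(C)(C)OC(=O)CBr | starting material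
20 | bromo(2-tert-butoxy-2-oxoethyl)zinc | CC(C)(C)OC(=O)C[Zn]Br | intermediate
21 | tert-butyl [(5S)-5-[(1S,2R,5S)-menthyloxy]-2-oxo-2,5-dihydrofuran-3-yl]acetate | CC(C)(C)OC(=O)CC1=C[C@@H](O[C@H]2C[C@@H](C)CC[C@@H]2C(C)C)OC1=O | intermediate
22 | 5,7-di-tert-butyl-3-phenyl-2-(hydroazulen-3-yloxy)-2,3-dihydrobenzoxazole (adduct of 12, aminal center undefined) | C=C1CCCC(C)(C)[C@@H]2CC[C@](C)(OC3Oc4c(C(C)(C)C)cc(C(C)(C)C)cc4N3c5ccccc5)[C@H]12 | intermediate
23 | tert-butyl {(3R,4R,5S)-5-[(1S,2R,5S)-menthyloxy]-2-oxo-4-[(3R,3aS,8aR)-3,8,8-trimethyl-4-methylidenedecahydroazulen-3-yl]oxolan-3-yl}acetate | C=C1CCCC(C)(C)[C@@H]2CC[C@@](C)([C@@H]3[C@@H](O[C@H]4C[C@@H](C)CC[C@@H]4C(C)C)OC(=O)[C@@H]3CC(=O)OC(C)(C)C)[C@H]12 | intermediate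
24 | tert-butyl (3R,4R)-5-hydroxy-3-(hydroxymethyl)-4-[(3R,3aS,8aR)-3,8,8-trimethyl-4-methylidenedecahydroazulen-3-yl]pentanoate | C=C1CCCC(C)(C)[C@@H]2CC[C@@](C)([C@H](CO)[C@H](CO)CC(=O)OC(C)(C)C)[C@H]12 | intermediate
25 | (4R)-4-{(1R)-2-hydroxy-1-[(3R,3aS,8aR)-3,8,8-trimethyl-4-methylidenedecahydroazulen-3-yl]ethyl}oxolan-2-one | C=C1CCCC(C)(C)[C@@H]2CC[C@@](C)([C@H](CO)[C@@H]3COC(=O)C3)[C@H]12 | intermediate
26 | (2R)-2-[(3R)-5-oxooxolan-3-yl]-2-[(3R,3aS,8aR)-3,8,8-trimethyl-4-methylidenedecahydroazulen-3-yl]ethyl acetate | C=C1CCCC(C)(C)[C@@H]2CC[C@@](C)([C@H](COC(C)=O)[C@@H]3COC(=O)C3)[C@H]12 | target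

## Step count and risk

Total step count: 12.

Longest linear sequence: 7 steps (1, 3, 4, 5, 10, 11, 12). The butenolide branch (6, 7, 8, 9, 10, 11, 12) is equally long.

**Step 4.** Three things can go wrong here:
- The 7-endo closure may lose to iron-hydride reduction of the enone.
- It may lose to simple reduction of radical 8.
- Enolate 9 may be protonated before the aldol step.

The fallback sets out from 7 and comes back at 10. It removes the metal hydride altogether.
- Markovnikov hydroiodination of the trisubstituted alkene (Me3SiCl, NaI, H2O, MeCN, 0 °C) gives the tertiary iodide F1, which is used crude.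
- Et3B and air in toluene start an iodine-atom-transfer chain. The tertiary radical cyclizes onto the enone, and Et3B captures the α-keto radical at oxygen to give the diethylboron enolate F2.
- F2 adds to the methyl ketone in a closed aldol transition state and gives 10 after aqueous work-up.

**Step 10.** Three things can go wrong here:
- The hindered tertiary alcohol may not condense with the benzoxazolium salt.
- The bulky radical may add slowly to the trisubstituted acceptor.
- The cis-lactone may epimerize.

The fallback sets out from 12 and comes back at 23. It uses an isolable radical precursor and a decarboxylative fragmentation.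
- Acylation with methyl chlorooxoacetate (Et3N, DMAP, CH2Cl2) gives the methyl oxalate F3.
- One equivalent of aqueous CsOH in THF gives the cesium oxalate F4.
- Irradiation of F4 with 21, [Ir(dF(CF3)ppy)2(dtbbpy)]PF6 and water (10 equiv) in DME–DMF expels two molecules of CO2. It gives the same tertiary radical under essentially neutral conditions that protect the cis-lactone.

**Step 11.** The primary alkoxide may close onto the tert-butyl ester in the flask, and the new lactone would then be over-reduced to a triol.

The fallback sets out from 23 and comes back at 25. It replaces ester protection by a carboxylate that hydride cannot attack.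
- Me3SiOTf and 2,6-lutidine (CH2Cl2, 0 °C, then water) cleave the tert-butyl ester to the carboxylic acid F5.
- The lithium salt of F5 is reduced with LiBH4 at the lactone acetal only.
- Acidification to pH 3 closes the γ-lactone and gives 25, which is acetylated as in step 12.

## Further compounds

F1 | step 4 | (5E)-11-iodo-11-methyldodec-5-ene-2,7-dione | CC(C)(I)CCCC(=O)/C=C/CCC(C)=O
F2 | step 4 | rac-4-{3-[(diethylboranyl)oxy]-7,7-dimethylcyclohept-2-en-1-yl}butan-2-one | CC(=O)CC[C@@H]1C=C(OB(CC)CC)CCCC1(C)C
F3 | step 10 | rac-methyl (3S,3aS,8aR)-3,8,8-trimethyl-4-methylidenedecahydroazulen-3-yl oxalate | C=C1CCCC(C)(C)[C@@H]2CC[C@](C)(OC(=O)C(=O)OC)[C@H]12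
F4 | step 10 | rac-cesium 2-oxo-2-{[(3S,3aS,8aR)-3,8,8-trimethyl-4-methylidenedecahydroazulen-3-yl]oxy}acetate | C=C1CCCC(C)(C)[C@@H]2CC[C@](C)(OC(=O)C(=O)[O-])[C@H]12.[Cs+]
F5 | step 11 | {(3R,4R,5S)-5-[(1S,2R,5S)-menthyloxy]-2-oxo-4-[(3R,3aS,8aR)-3,8,8-trimethyl-4-methylidenedecahydroazulen-3-yl]oxolan-3-yl}acetic acid | C=C1CCCC(C)(C)[C@@H]2CC[C@@](C)([C@@H]3[C@@H](O[C@H]4C[C@@H](C)CC[C@@H]4C(C)C)OC(=O)[C@@H]3CC(=O)O)[C@H]12
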